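**Retrosynthetic overview**
1. Ring labels: A is the hydroxylated dibenzofuran ring, B the second dibenzofuran ring, C the phenol ring that carries the diaryl ether, and D the para-phenylene ring.
2. Asterelin A ⇒ its ring C methyl ether ⇒ a macrocyclic 9b-alkyl-dibenzofuran-3(9bH)-one, by a 1,2-shift of the bridge CH2 from C9b to C1 (large ring 17 → 18 atoms, ring A aromatises). That dienone ⇒ an 18-membered bis(diaryl ether) macrocycle with ring A as a 3-aryloxy-4-alkylphenol, by transannular C–C closure of the furan ring.
3. Macrocycle ⇒ two B-alkyl Suzuki couplings. The B–CH2CH2–C coupling closes the ring and the D–CH2CH2–A coupling joins the halves. The reactivity order C–I > C–Br > C–Cl fixes the orientation.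
4. Halves ⇒ two Ullmann ethers. A–O–B comes from resorcinol and 1-bromo-3-iodobenzene, then para-iodination. C–O–D comes from 4-chlorophenol (ortho-iodination, O-methylation) and 4-bromophenol. Both C2 bridges come from potassium vinyltrifluoroborate.
5. Order of ring formation: the 18-membered macrocycle first, then the furan ring, then re-aromatised ring A through the shift.

Assumption: the SMILES holds no stereocentre and no stereodescriptor, so asterelin A is made as the one constitution drawn and no enantioselective step is needed.

**Route**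

Step 1
Reactants: 1 resorcinol; 2 1-bromo-3-iodobenzene
Product: 3 3-(3-bromophenoxy)phenol
Conditions: 1 (3 equiv), CuI (10 mol %), picolinic acid (20 mol %), K3PO4 (2 equiv), DMSO, 80 °C
Reagents that add atoms: none
Why: Ullmann-type C–O coupling in which copper takes the C–I bond far faster than C–Br, while the threefold excess of the symmetric diol keeps the arylation at the mono stage.

Step 2
Reactants: 3 3-(3-bromophenoxy)phenol
Product: 4 3-(3-bromophenoxy)-4-iodophenol
Conditions: NIS (1.0 equiv), TsOH·H2O (1 equiv), MeCN, 0 °C to rt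
Reagents that add atoms: N-iodosuccinimide, O=C1CCC(=O)N1I
Why: Electrophilic aromatic iodination goes para to the free OH, the strongest donor (a site also ortho to the aryloxy group), and the bromophenyl ring is too electron-poor to compete.

Step 3
Reactants: 5 4-chlorophenol
Product: 7 4-chloro-2-iodo-1-methoxybenzene, via 4-chloro-2-iodophenol 6 (not isolated)
Conditions: NIS (1.05 equiv), TsOH·H2O (10 mol %), MeCN, rt; then K2CO3 (3 equiv), MeI (2.5 equiv), 40 °C, same flask
Reagents that add atoms: N-iodosuccinimide, O=C1CCC(=O)N1I; iodomethane, CI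
Why: Electrophilic iodination can only go ortho to OH because Cl blocks the para site, and the Williamson methylation in the same flask masks the phenol that must stay inert in the later oxidation.

Step 4
Reactants: 7 4-chloro-2-iodo-1-methoxybenzene; 8 4-bromophenol
Product: 9 2-(4-bromophenoxy)-4-chloro-1-methoxybenzene
Conditions: CuI (10 mol %), picolinic acid (20 mol %), K3PO4 (2 equiv), DMSO, 80 °C
Reagents that add atoms: none
Why: Ullmann-type C–O coupling at the C–I bond, with the C–Br of the electron-rich phenoxide partner and the C–Cl of 7 much slower at this temperature.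

Step 5
Reactants: 9 2-(4-bromophenoxy)-4-chloro-1-methoxybenzene; 10 potassium vinyltrifluoroborate
Product: 11 4-chloro-2-(4-ethenylphenoxy)-1-methoxybenzene
Conditions: PdCl2(dppf) (2 mol %), Et3N (1.5 equiv), n-PrOH, reflux
Reagents that add atoms: none
Why: Suzuki–Miyaura vinylation in which zerovalent palladium with dppf inserts into C–Br and leaves the electron-rich C–Cl untouched.

Step 6
Reactants: 11 4-chloro-2-(4-ethenylphenoxy)-1-methoxybenzene; 4 3-(3-bromophenoxy)-4-iodophenol
Product: 13 3-(3-bromophenoxy)-4-{2-[4-(5-chloro-2-methoxyphenoxy)phenyl]ethyl}phenol, via B-alkyl-9-BBN borane 12 (not isolated)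
Conditions: 9-BBN (1.2 equiv), THF, 0 °C to rt; then 4, PdCl2(dppf) (5 mol %), 3 M aq K3PO4 (4 equiv), DMF, rt to 40 °C
Reagents that add atoms: none
Why: Anti-Markovnikov hydroboration and B-alkyl Suzuki–Miyaura coupling build the saturated D–CH2CH2–A bridge directly, since only C–I undergoes oxidative addition at or below 40 °C and C–Br and C–Cl are kept for later.

Step 7
Reactants: 13 3-(3-bromophenoxy)-4-{2-[4-(5-chloro-2-methoxyphenoxy)phenyl]ethyl}phenol; 10 potassium vinyltrifluoroborate
Product: 14 4-{2-[4-(5-chloro-2-methoxyphenoxy)phenyl]ethyl}-3-(3-ethenylphenoxy)phenol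
Conditions: PdCl2(dppf) (3 mol %), Et3N (2 equiv), n-PrOH, reflux
Reagents that add atoms: none
Why: Suzuki–Miyaura vinylation of the ring B bromide, which tolerates the free phenol and again spares the aryl chloride.

Step 8
Reactants: 14 4-{2-[4-(5-chloro-2-methoxyphenoxy)phenyl]ethyl}-3-(3-ethenylphenoxy)phenol
Product: 16 18-membered bis(diaryl ether) macrocycle (ring A phenol; ring C methyl ether), via B-alkyl-9-BBN borane 15 (not isolated)
Conditions: 9-BBN (2.5 equiv), THF, rt; then syringe-pump addition to Pd(OAc)2 (10 mol %), SPhos (20 mol %), K3PO4 (4 equiv), THF/H2O, 65 °C, final 2 mM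
Reagents that add atoms: none
Why: 9-BBN adds anti-Markovnikov to the styrene and the electron-rich biaryl phosphine lets zerovalent palladium insert into the last halide, so an intramolecular B-alkyl Suzuki–Miyaura coupling under pseudo-high dilution closes a flexible, essentially strain-free 18-membered ring.

Step 9
Reactants: 16 18-membered bis(diaryl ether) macrocycle (ring A phenol; ring C methyl ether)
Product: 18 asterelin A ring C methyl ether, via macrocyclic 9b-alkyl dienone 17 (not isolated)
Conditions: PhI(OAc)2 (1.0 equiv), (CF3)2CHOH, 0 °C, 5 mM, 30 min; then TfOH (3 equiv), 0 to 50 °C, same flask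
Reagents that add atoms: none
Why: Proposed new method: a transannular dearomatising arylation followed in the same flask by a ring-expanding dienone–phenol 1,2-shift; PhI(OAc)2 turns the only free phenol (ring A) into a phenoxenium-type species whose para carbon, the one carrying the CH2CH2 bridge, is captured Friedel–Crafts fashion by the neighbouring aryloxy ring B at its ortho carbon para to the other bridge (five-membered closure, the other ortho site being shielded by that bridge), which gives the usnic-acid-like dienone 17 as a racemate and shrinks the large ring from 18 to 17 atoms; after O-protonation by TfOH the only group on C9b that can migrate productively is the bridge CH2 (ring B is locked in the furan ring and C4a carries oxygen), so it shifts to C1, the cation left at C9b is benzylic to ring B and conjugated with the furan oxygen, and loss of H+ aromatises ring A, erases the transient stereocentre, re-expands the ring to 18 atoms and pays for the added strain with aromatisation energy, while also moving the alkyl group to the position meta to both oxygens that electrophilic chemistry on resorcinol cannot reach; solvent or acetate adducts at the para carbon re-ionise in acid and feed the same channel; the closest known reaction types are trivalent-iodine phenol dearomatisation with arene capture (spirodienone synthesis) and the acid-catalysed dienone–phenol rearrangement, neither shown on a 3-aryloxy-4-alkylphenol or across a macrocycle.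

Step 10
Reactants: 18 asterelin A ring C methyl ether
Product: 19 asterelin A
Conditions: BBr3 (4 equiv), CH2Cl2, −78 °C to rt; then H2O
Reagents that add atoms: none
Why: Lewis-acid ether cleavage with BBr3 removes the only alkyl aryl ether, the diaryl ether and dibenzofuran C–O bonds being inert, and no stereocentre is involved.

**Compound list**
1 | resorcinol (benzene-1,3-diol) | Oc1cccc(O)c1 | starting material
2 | 1-bromo-3-iodobenzene | Brc1cccc(I)c1 | starting material
3 | 3-(3-bromophenoxy)phenol | Oc1cccc(Oc2cccc(Br)c2)c1 | intermediate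
4 | 3-(3-bromophenoxy)-4-iodophenol | Oc1ccc(I)c(Oc2cccc(Br)c2)c1 | intermediate
5 | 4-chlorophenol | Oc1ccc(Cl)cc1 | starting material
6 | 4-chloro-2-iodophenol (not isolated) | Oc1ccc(Cl)cc1I | intermediate
7 | 4-chloro-2-iodo-1-methoxybenzene | COc1ccc(Cl)cc1I | intermediate
8 | 4-bromophenol | Oc1ccc(Br)cc1 | starting material
9 | 2-(4-bromophenoxy)-4-chloro-1-methoxybenzene | COc1ccc(Cl)cc1Oc1ccc(Br)cc1 | intermediate
10 | potassium vinyltrifluoroborate | [K+].C=C[B-](F)(F)F | starting material
11 | 4-chloro-2-(4-ethenylphenoxy)-1-methoxybenzene | COc1ccc(Cl)cc1Oc1ccc(C=C)cc1 | intermediate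
12 | 9-{2-[4-(5-chloro-2-methoxyphenoxy)phenyl]ethyl}-9-borabicyclo[3.3.1]nonane (not isolated) | COc1ccc(Cl)cc1Oc1ccc(CCB2C3CCCC2CCC3)cc1 | intermediate
13 | 3-(3-bromophenoxy)-4-{2-[4-(5-chloro-2-methoxyphenoxy)phenyl]ethyl}phenol | COc1ccc(Cl)cc1Oc1ccc(CCc2ccc(O)cc2Oc2cccc(Br)c2)cc1 | intermediate
14 | 4-{2-[4-(5-chloro-2-methoxyphenoxy)phenyl]ethyl}-3-(3-ethenylphenoxy)phenol | COc1ccc(Cl)cc1Oc1ccc(CCc2ccc(O)cc2Oc2cccc(C=C)c2)cc1 | intermediate
15 | B-alkyl-9-BBN borane from 14, boron on the terminal carbon of the former ring B vinyl group (not isolated) | COc1ccc(Cl)cc1Oc1ccc(CCc2ccc(O)cc2Oc2cccc(CCB3C4CCCC3CCC4)c2)cc1 | intermediate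
16 | 18-membered macrocycle A–O–B–CH2CH2–C–O–D–CH2CH2–A; ring A is a 3-aryloxy-4-alkylphenol, ring B is meta-linked, ring C is a 2-aryloxy-4-alkylanisole, ring D is para-linked | COc1ccc2cc1Oc1ccc(cc1)CCc1ccc(O)cc1Oc1cccc(CC2)c1 | intermediate
17 | racemic macrocyclic 9b-alkyl-dibenzofuran-3(9bH)-one; the ring D bridge sits on sp3 C9b and the ring C bridge on C7, with C1=C2 and C4=C4a double bonds and a 17-membered large ring (not isolated) | COc1ccc2cc1Oc1ccc(cc1)CCC13C=CC(=O)C=C1Oc1cc(CC2)ccc13 | intermediate
18 | asterelin A ring C methyl ether (dibenzofuran-3-ol with the ring D bridge on C1 and the ring C bridge on C7) | Oc1cc2c3c(c1)oc1cc(ccc13)CCc1ccc(OC)c(c1)Oc1ccc(cc1)CC2 | intermediate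
19 | asterelin A | Oc1cc2c3c(c1)oc1cc(ccc13)CCc1ccc(O)c(c1)Oc1ccc(cc1)CC2 | target

**Totals**
Total step count: 10.
Longest linear sequence: 8 steps (5 → 7 → 9 → 11 → 13 → 14 → 16 → 18 → 19, steps 3 to 10).

**Three steps most likely to fail**

Step 9 (the proposed new step).
- Risks: the oxidised phenol may lose a benzylic proton to give a para-quinone methide or be trapped by solvent. The shift may also be slow because the protonated vinylogous ester is a well-stabilised cation.
- Fallback, all known chemistry, setting out from 16 and coming back at 18. First, 16 is oxidised with PhI(OAc)2 in MeCN/H2O at 0 °C to the macrocyclic para-quinol F1. TFA in CH2Cl2 then triggers the classical quinol-to-hydroquinone rearrangement, in which the bridge CH2 moves to the neighbouring unsubstituted carbon, and gives the ring-enlarged hydroquinone F2. TBSCl/imidazole silylates only the unhindered hydroxyl to give the mono-silyl ether F3. Tf2O/pyridine converts the flanked hydroxyl into the aryl triflate F4. Pd(OAc)2, PCy3·HBF4 and K2CO3 in DMA at 120 °C close the biaryl bond by intramolecular direct C–H arylation to the silylated dibenzofuran F5, and TBAF releases 18.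

Step 8.
- Risks: oligomers and protodeboronation may compete with macrocyclisation on an electron-rich aryl chloride.
- Fallback, setting out from 14 and coming back at 16. The C–Cl bond of 14 is vinylated with 10 (Pd(OAc)2, SPhos, K2CO3, THF/H2O, 80 °C) to the divinyl compound F6. Ring-closing metathesis with the second-generation Grubbs catalyst (toluene, 2 mM, 60 °C) gives the macrocyclic stilbene F7 as an E/Z mixture. Hydrogenation (H2, Pd/C, EtOAc) then gives 16.

Step 6.
- Risk: the iodide of 4 is hindered and sits on a phenoxide ring, so the preference for C–I over C–Br may erode.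
- Fallback, setting out from 9 and coming back at 13. Sonogashira coupling of 9 with trimethylsilylacetylene (PdCl2(PPh3)2, CuI, Et3N, 70 °C) gives the silyl alkyne F8, and K2CO3/MeOH gives the terminal alkyne F9. A second Sonogashira coupling with 4 at rt, where only C–I reacts, gives the diaryl alkyne F10. Diimide (TsNHNH2, NaOAc, THF/H2O, reflux) saturates the triple bond without touching C–Br or C–Cl and delivers 13.

**Further compounds**
F1 | step 9 | macrocyclic para-quinol (racemic; ring A is a 4-alkyl-4-hydroxy-3-aryloxycyclohexa-2,5-dienone) | COc1ccc2cc1Oc1ccc(cc1)CCC1(O)C=CC(=O)C=C1Oc1cccc(CC2)c1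
F2 | step 9 | ring-enlarged hydroquinone (ring A is a 2-alkyl-6-aryloxybenzene-1,4-diol) | COc1ccc2cc1Oc1ccc(cc1)CCc1cc(O)cc(c1O)Oc1cccc(CC2)c1
F3 | step 9 | mono-silyl ether (TBS on the unhindered ring A hydroxyl) | COc1ccc2cc1Oc1ccc(cc1)CCc1cc(O[Si](C)(C)C(C)(C)C)cc(c1O)Oc1cccc(CC2)c1
F4 | step 9 | aryl triflate (OTf between the bridge and the aryloxy group of ring A) | COc1ccc2cc1Oc1ccc(cc1)CCc1cc(O[Si](C)(C)C(C)(C)C)cc(c1OS(=O)(=O)C(F)(F)F)Oc1cccc(CC2)c1
F5 | step 9 | silylated dibenzofuran (3-O-TBS ether of 18) | CC(C)(C)[Si](C)(C)Oc1cc2c3c(c1)oc1cc(ccc13)CCc1ccc(OC)c(c1)Oc1ccc(cc1)CC2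
F6 | step 8 | divinyl compound 4-{2-[4-(5-ethenyl-2-methoxyphenoxy)phenyl]ethyl}-3-(3-ethenylphenoxy)phenol | COc1ccc(C=C)cc1Oc1ccc(CCc2ccc(O)cc2Oc2cccc(C=C)c2)cc1
F7 | step 8 | macrocyclic stilbene (E/Z mixture, B–CH=CH–C bridge) | COc1ccc2cc1Oc1ccc(cc1)CCc1ccc(O)cc1Oc1cccc(C=C2)c1
F8 | step 6 | silyl alkyne 4-chloro-1-methoxy-2-{4-[(trimethylsilyl)ethynyl]phenoxy}benzene | COc1ccc(Cl)cc1Oc1ccc(C#C[Si](C)(C)C)cc1
F9 | step 6 | terminal alkyne 4-chloro-2-(4-ethynylphenoxy)-1-methoxybenzene | COc1ccc(Cl)cc1Oc1ccc(C#C)cc1
F10 | step 6 | diaryl alkyne 3-(3-bromophenoxy)-4-{[4-(5-chloro-2-methoxyphenoxy)phenyl]ethynyl}phenol | COc1ccc(Cl)cc1Oc1ccc(C#Cc2ccc(O)cc2Oc2cccc(Br)c2)cc1
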